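**Plan**
- Retrosynthesis: the three O–S bonds are cut first, then the two O–benzyl bonds, then C3–C4 of ring C, and last the O1–C2 ether bond.
- Enabling feature: in ring C (O1, C2, C3, C4, C4a, C8a) the enol carbon C3 and the ketone carbon C4 are neighbours that both carry oxygen, a 1,2-dione in disguise. C3–C4 can therefore be made from two aldehyde carbons, with C4 (on ring A) acting as the acyl anion.
- Forward: rings A and B are bought. A Mitsunobu etherification joins O1 to C2, reduction and double oxidation give the dialdehyde, and a carbene-catalysed benzoin closes ring C.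
- Oxidation to the 3,4-dione and enolization make ring C aromatic; hydrogenolysis and trisulfation finish the synthesis.
- Stereochemistry: the target has no stereocentre. C2 is carried racemic, the C3 carbinol forms without control, and both vanish on enolization in step 6.

Key step: step 5

Assumption: the neutral tris(hydrogen sulfate) as drawn is taken as the compound to deliver; it is released from its pyridinium salt by proton exchange and should be handled cold and promptly, because aryl hydrogen sulfates hydrolyse in their own acidity.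

**Route**

Step 1
Reactants: 1 (±)-2-hydroxy-2-(4-hydroxy-3-methoxyphenyl)acetic acid (DL-vanillylmandelic acid)
Product: 2 benzyl (±)-2-[4-(benzyloxy)-3-methoxyphenyl]-2-hydroxyacetate
Conditions: BnBr (2.2 equiv), K2CO3 (2.5 equiv), DMF, 23 °C, N2
Reagents that add atoms: benzyl bromide, BrCc1ccccc1
Why: Williamson-type O-alkylation, in which K2CO3 ionises only the carboxylic acid and the phenol, so benzyl bromide should give the benzyl ester and the aryl benzyl ether while the secondary carbinol stays free and the benzylic centre stays racemic.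

Step 2
Reactants: 2 benzyl (±)-2-[4-(benzyloxy)-3-methoxyphenyl]-2-hydroxyacetate; 3 4-(benzyloxy)-2-hydroxybenzaldehyde
Product: 4 benzyl (±)-2-[5-(benzyloxy)-2-formylphenoxy]-2-[4-(benzyloxy)-3-methoxyphenyl]acetate
Conditions: PPh3 (1.3 equiv), DIAD (1.3 equiv), THF, 0 → 23 °C
Reagents that add atoms: none
Why: Mitsunobu etherification, in which the acidic ortho-formyl phenol protonates the PPh3–DIAD betaine and its phenoxide displaces the alkoxyphosphonium group at a benzylic carbon that is further activated by the ester and has no β-hydrogen, joining O1 to C2 as a racemic centre.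

Step 3
Reactants: 4 benzyl (±)-2-[5-(benzyloxy)-2-formylphenoxy]-2-[4-(benzyloxy)-3-methoxyphenyl]acetate
Product: 5 (±)-2-[4-(benzyloxy)-3-methoxyphenyl]-2-[5-(benzyloxy)-2-(hydroxymethyl)phenoxy]ethan-1-ol
Conditions: LiAlH4 (2 equiv), THF, 0 °C; then H2O, aq NaOH
Reagents that add atoms: none
Why: Hydride reduction with LiAlH4 should take the aldehyde and the benzyl ester to primary alcohols in one operation, while the aryl, benzyl and benzylic aryl ethers are inert to it.

Step 4
Reactants: 5 (±)-2-[4-(benzyloxy)-3-methoxyphenyl]-2-[5-(benzyloxy)-2-(hydroxymethyl)phenoxy]ethan-1-ol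
Product: 6 (±)-4-(benzyloxy)-2-{1-[4-(benzyloxy)-3-methoxyphenyl]-2-oxoethoxy}benzaldehyde
Conditions: (COCl)2, DMSO, CH2Cl2, −78 °C; iPr2NEt, −78 → −30 °C; pH 7 buffer; used crude at once
Reagents that add atoms: none
Why: Swern oxidation, in which both hydroxyls become alkoxysulfonium ions at −78 °C before any base is present, so the hindered amine should release the two aldehydes together without a lactol stage or over-oxidation, and the cold buffered quench limits enolization of the α-aryloxy aldehyde.

Step 5
Reactants: 6 (±)-4-(benzyloxy)-2-{1-[4-(benzyloxy)-3-methoxyphenyl]-2-oxoethoxy}benzaldehyde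
Product: 7 7-(benzyloxy)-2-[4-(benzyloxy)-3-methoxyphenyl]-3-hydroxychroman-4-one (racemic, cis/trans mixture)
Conditions: 2-(pentafluorophenyl)-6,7-dihydro-5H-pyrrolo[2,1-c][1,2,4]triazol-2-ium tetrafluoroborate (15 mol %), Et3N (15 mol %), toluene (0.05 M), 23 °C, Ar
Reagents that add atoms: none
Why: Et3N frees the triazolylidene, which adds reversibly to the aromatic aldehyde carbon (C4); proton transfer gives the Breslow intermediate, whose nucleophilic carbon attacks the neighbouring aliphatic aldehyde carbon (C3), and collapse of the adduct releases the carbene and the 3-hydroxy-4-ketone. The closest known reaction type is the carbene-catalysed intramolecular crossed benzoin cyclization of dialdehydes and of 2-(2-oxoalkoxy)benzaldehydes to 3-hydroxychroman-4-ones. Ring C closes in the 6-exo-trig mode. The C3 carbinol forms next to the racemic C2 centre under substrate control only (aryl group equatorial in a chair-like transition state), and a diastereomer mixture is acceptable because both centres are cleared in step 6. The step needs the carbene pathway to outrun amine enolization of the α-aryloxy aldehyde (aldol closure to a dihydrobenzofuran) and needs the Breslow intermediate to form at the aromatic aldehyde, since one formed at the aliphatic aldehyde could expel the aryloxide. This should be secured by the open, conjugated aromatic aldehyde against an aliphatic aldehyde shielded by a fully substituted neighbour, by the reversibly adding, weakly basic N-pentafluorophenyl carbene, and by using only a catalytic amount of a weak amine; any 4-hydroxy-3-ketone regioisomer would converge on the same dione in step 6.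

Step 6
Reactants: 7 7-(benzyloxy)-2-[4-(benzyloxy)-3-methoxyphenyl]-3-hydroxychroman-4-one
Product: 9 7-(benzyloxy)-2-[4-(benzyloxy)-3-methoxyphenyl]-3-hydroxy-4H-chromen-4-one, via chromane-3,4-dione 8 (not isolated)
Conditions: Dess–Martin periodinane (1,1,1-triacetoxy-1,1-dihydro-1,2-benziodoxol-3(1H)-one, 1.3 equiv), CH2Cl2, 0 → 23 °C; aq Na2S2O3/NaHCO3 work-up
Reagents that add atoms: none
Why: Dess–Martin oxidation of an acyloin to the 1,2-dione, after which the doubly activated C2–H should shift to oxygen so that the dione enolizes to the aromatic 3-hydroxy-4-pyranone, clearing both stereocentres; only a slight excess of oxidant is used to spare the new enol.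

Step 7
Reactants: 9 7-(benzyloxy)-2-[4-(benzyloxy)-3-methoxyphenyl]-3-hydroxy-4H-chromen-4-one
Product: 10 3,7-dihydroxy-2-(4-hydroxy-3-methoxyphenyl)-4H-chromen-4-one (geraldol)
Conditions: H2 (1 atm), 10% Pd/C, THF/MeOH, 23 °C
Reagents that add atoms: none
Why: Catalytic hydrogenolysis of the two aryl benzyl ethers over Pd/C, under which the tetrasubstituted C2=C3 bond of the pyranone and the ring carbonyl should not be reduced at 1 atm.

Step 8
Reactants: 10 3,7-dihydroxy-2-(4-hydroxy-3-methoxyphenyl)-4H-chromen-4-one (geraldol)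
Product: 12 2-[3-methoxy-4-(sulfooxy)phenyl]-4-oxo-4H-chromene-3,7-diyl bis(hydrogen sulfate) (CNP0382475.0), via tris(pyridinium) trisulfate 11 (not isolated)
Conditions: SO3·pyridine (15 equiv), pyridine, 60 °C; then sulfonic acid resin Dowex 50WX8 (H+ form), H2O/MeOH, 0 °C; freeze-drying
Reagents that add atoms: sulfur trioxide–pyridine complex, O=S(=O)([O-])[n+]1ccccc1
Why: O-Sulfation of the two phenolic and the one enolic hydroxyl with excess SO3·pyridine (no 5-hydroxyl is present, and the hydrogen-bonded 3-hydroxyl should react at 60 °C with reagent in excess), followed by cold cation exchange of pyridinium for protons to release the tris(hydrogen sulfate).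

**Compound list**

1 | (±)-2-hydroxy-2-(4-hydroxy-3-methoxyphenyl)acetic acid (DL-vanillylmandelic acid) | COc1cc(C(O)C(=O)O)ccc1O | starting material
2 | benzyl (±)-2-[4-(benzyloxy)-3-methoxyphenyl]-2-hydroxyacetate | COc1cc(C(O)C(=O)OCc2ccccc2)ccc1OCc1ccccc1 | intermediate
3 | 4-(benzyloxy)-2-hydroxybenzaldehyde | O=Cc1ccc(OCc2ccccc2)cc1O | starting material
4 | benzyl (±)-2-[5-(benzyloxy)-2-formylphenoxy]-2-[4-(benzyloxy)-3-methoxyphenyl]acetate | O=Cc1ccc(OCc2ccccc2)cc1OC(C(=O)OCc1ccccc1)c1ccc(OCc2ccccc2)c(OC)c1 | intermediate
5 | (±)-2-[4-(benzyloxy)-3-methoxyphenyl]-2-[5-(benzyloxy)-2-(hydroxymethyl)phenoxy]ethan-1-ol | OCc1ccc(OCc2ccccc2)cc1OC(CO)c1ccc(OCc2ccccc2)c(OC)c1 | intermediate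
6 | (±)-4-(benzyloxy)-2-{1-[4-(benzyloxy)-3-methoxyphenyl]-2-oxoethoxy}benzaldehyde | O=Cc1ccc(OCc2ccccc2)cc1OC(C=O)c1ccc(OCc2ccccc2)c(OC)c1 | intermediate
7 | 7-(benzyloxy)-2-[4-(benzyloxy)-3-methoxyphenyl]-3-hydroxychroman-4-one (racemic, cis/trans mixture) | O=C1c2ccc(OCc3ccccc3)cc2OC(c2ccc(OCc3ccccc3)c(OC)c2)C1O | intermediate
8 | 7-(benzyloxy)-2-[4-(benzyloxy)-3-methoxyphenyl]chromane-3,4-dione (racemic, not isolated) | O=C1c2ccc(OCc3ccccc3)cc2OC(c2ccc(OCc3ccccc3)c(OC)c2)C1=O | intermediate
9 | 7-(benzyloxy)-2-[4-(benzyloxy)-3-methoxyphenyl]-3-hydroxy-4H-chromen-4-one | COc1cc(-c2oc3cc(OCc4ccccc4)ccc3c(=O)c2O)ccc1OCc1ccccc1 | intermediate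
10 | 3,7-dihydroxy-2-(4-hydroxy-3-methoxyphenyl)-4H-chromen-4-one (geraldol) | COc1cc(-c2oc3cc(O)ccc3c(=O)c2O)ccc1O | intermediate
11 | tris(pyridinium) 2-(3-methoxy-4-sulfonatooxyphenyl)-4-oxo-4H-chromene-3,7-diyl bis(sulfate) (not isolated) | COc1cc(-c2oc3cc(OS(=O)(=O)[O-])ccc3c(=O)c2OS(=O)(=O)[O-])ccc1OS(=O)(=O)[O-].c1cc[nH+]cc1.c1cc[nH+]cc1.c1cc[nH+]cc1 | intermediate
12 | 2-[3-methoxy-4-(sulfooxy)phenyl]-4-oxo-4H-chromene-3,7-diyl bis(hydrogen sulfate) (CNP0382475.0) | COc1cc(-c2oc3cc(OS(=O)(=O)O)ccc3c(=O)c2OS(=O)(=O)O)ccc1OS(=O)(=O)O | target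

**Step count and risks**

Total step count: 8. Longest linear sequence: 8 steps (1 to 12; compound 3 enters as a purchased partner in step 2).

Steps most likely to fail:

Step 5. The carbene may engage the aliphatic aldehyde instead of the aromatic one; the acyl anion equivalent formed there can expel the neighbouring aryloxide (internal redox to an aryl ester). Alternatively the amine may enolize the α-aryloxy aldehyde, leading to aldol closure to the five-membered ring. The fallback replaces umpolung catalysis by a reductive ketyl coupling. Setting out from 6, SmI2 (2.5 equiv) with t-BuOH in THF at −78 °C should reduce the aromatic aldehyde first and close the same C3–C4 bond by pinacol coupling, giving 7-(benzyloxy)-2-[4-(benzyloxy)-3-methoxyphenyl]chromane-3,4-diol F1. Swern oxidation of both carbinols ((COCl)2, DMSO, CH2Cl2, −78 °C, then Et3N) should then lead through dione 8 to flavonol 9, where the route is rejoined.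

Step 8. Esterification may stop short at the hydrogen-bonded 3-hydroxyl, and sulfate may be lost by acid hydrolysis during proton exchange, leaving ionic partial sulfates that cannot be separated. The fallback uses masked sulfate diesters. Setting out from 10, 2,2,2-trichloroethyl chlorosulfate with Et3N and DMAP in THF (0 → 23 °C) should give the neutral 2-{3-methoxy-4-[(2,2,2-trichloroethoxy)sulfonyloxy]phenyl}-4-oxo-4H-chromene-3,7-diyl bis(2,2,2-trichloroethyl sulfate) F2, which can be purified on silica. Zn dust and HCO2NH4 in MeOH should unmask it to the tris(ammonium) trisulfate F3, and a short pass through the sulfonic acid resin (H+ form) at 0 °C returns 12.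

Step 4. The new α-aryloxy aldehyde may enolize during the amine stage, with aldol closure onto the aromatic aldehyde, and chloride may capture the electron-rich benzylic alkoxysulfonium ion. The fallback uses two chemoselective, amine-free oxidations with an isolable intermediate. Setting out from 5, activated MnO2 in CH2Cl2 at 23 °C should oxidize only the benzylic alcohol to (±)-4-(benzyloxy)-2-{1-[4-(benzyloxy)-3-methoxyphenyl]-2-hydroxyethoxy}benzaldehyde F4. Dess–Martin periodinane with NaHCO3 in CH2Cl2 at 0 °C then makes the fragile aliphatic aldehyde last, returning 6 just before step 5.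

**Further compounds**

F1 | step 5 | 7-(benzyloxy)-2-[4-(benzyloxy)-3-methoxyphenyl]chromane-3,4-diol (racemic, diastereomer mixture) | OC1c2ccc(OCc3ccccc3)cc2OC(c2ccc(OCc3ccccc3)c(OC)c2)C1O
F2 | step 8 | 2-{3-methoxy-4-[(2,2,2-trichloroethoxy)sulfonyloxy]phenyl}-4-oxo-4H-chromene-3,7-diyl bis(2,2,2-trichloroethyl sulfate) | COc1cc(-c2oc3cc(OS(=O)(=O)OCC(Cl)(Cl)Cl)ccc3c(=O)c2OS(=O)(=O)OCC(Cl)(Cl)Cl)ccc1OS(=O)(=O)OCC(Cl)(Cl)Cl
F3 | step 8 | tris(ammonium) 2-(3-methoxy-4-sulfonatooxyphenyl)-4-oxo-4H-chromene-3,7-diyl bis(sulfate) | COc1cc(-c2oc3cc(OS(=O)(=O)[O-])ccc3c(=O)c2OS(=O)(=O)[O-])ccc1OS(=O)(=O)[O-].[NH4+].[NH4+].[NH4+]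
F4 | step 4 | (±)-4-(benzyloxy)-2-{1-[4-(benzyloxy)-3-methoxyphenyl]-2-hydroxyethoxy}benzaldehyde | O=Cc1ccc(OCc2ccccc2)cc1OC(CO)c1ccc(OCc2ccccc2)c(OC)c1
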